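## Retrosynthetic overview

- **Feature:** C3 of the dihydropyran ring C is a tertiary CH bonded to three carbons: C4 (benzylic CH2 on ring A), C1' (ring B) and C2 (the OCH2). Each of these bonds can be made by a 1,2-shift from boron to carbon. The target is (3R).
- **Ring C** is opened at O1–C2 (Mitsunobu etherification). C2 comes from a CH2 insertion into a C3–B bond, followed by oxidation.
- **C3** is the carbon atom of CH2Cl2. C3–C4 and C3–C1' form in one flask from the ring A benzylboronic ester of (R,R)-1,2-dicyclohexylethane-1,2-diol, LiCHCl2 and the ring B Grignard reagent.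
- **Fragments:** the benzylboronate comes from directed ortho-lithiation of doubly protected 5-methoxyresorcinol and capture by the chiral (chloromethyl)boronate. The ring B/D bromide comes from 4-bromoresorcinol by silylation, propargylation and a Claisen cascade.
- **Ring order:** rings A and B are bought, ring D closes in step 7, ring C closes in step 12.

Key step: step 8

Remark: isoflavan numbering is used (O1, C2, C3, C4, C4a to C8a for rings C and A; C1' to C6' for ring B). TIPS = triisopropylsilyl, MOM = methoxymethyl.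

## Route

Step 1
Reactants: 1 5-methoxyresorcinol
Product: 2 3-methoxy-5-(triisopropylsilyloxy)phenol
Conditions: TIPSCl (1.0 equiv, slow addition), imidazole, DMF, 0 °C → rt
Reagents that add atoms: triisopropylsilyl chloride, CC(C)[Si](Cl)(C(C)C)C(C)C
Why: Silyl ether formation at one of two equivalent phenols, in which slow addition of one equivalent of the bulky chloride should favour the mono-ether while unreacted diol and bis-ether are separable and recyclable.

Step 2
Reactants: 2 3-methoxy-5-(triisopropylsilyloxy)phenol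
Product: 3 triisopropyl[3-methoxy-5-(methoxymethoxy)phenoxy]silane
Conditions: MOMCl, iPr2NEt, CH2Cl2, 0 °C → rt
Reagents that add atoms: chloromethyl methyl ether, COCCl
Why: O-alkylation of the phenol with a chloromethyl ether under amine base (acetal protection) installs the directing group on the oxygen that becomes O1, and the aryl TIPS ether is inert to these conditions.

Step 3
Reactants: 4 triisopropyl borate; 5 chloroiodomethane; 6 (R,R)-1,2-dicyclohexylethane-1,2-diol
Product: 9 (4R,5R)-2-(chloromethyl)-4,5-dicyclohexyl-1,3,2-dioxaborolane, via lithium (chloromethyl)triisopropoxyborate 7 (not isolated), via diisopropyl (chloromethyl)boronate 8 (not isolated)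
Conditions: n-BuLi added to 4 + 5, THF, −78 °C; HCl (2 M in Et2O), −78 °C → rt; then 6, rt
Reagents that add atoms: triisopropyl borate 4, CC(C)OB(OC(C)C)OC(C)C; chloroiodomethane 5, ClCI
Why: Iodine–lithium exchange in the presence of the borate gives chloromethyllithium that is trapped at once as borate 7, acid frees boronate 8, and transesterification with the chelating diol (Matteson-type preparation of a halomethylboronic ester) gives 9 without touching the two carbinol stereocentres.

Step 4
Reactants: 3 triisopropyl[3-methoxy-5-(methoxymethoxy)phenoxy]silane; 9 (4R,5R)-2-(chloromethyl)-4,5-dicyclohexyl-1,3,2-dioxaborolane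
Product: 12 (4R,5R)-4,5-dicyclohexyl-2-[2-methoxy-6-(methoxymethoxy)-4-(triisopropylsilyloxy)benzyl]-1,3,2-dioxaborolane, via ring A aryllithium 10 (not isolated), via lithium aryl(chloromethyl)borate 11 (not isolated)
Conditions: n-BuLi (1.1 equiv), THF, 0 °C, 1 h; 9 (1.2 equiv), −78 °C → rt, then 40 °C
Reagents that add atoms: none
Why: Directed ortho-metalation takes place at the only position flanked by the two coordinating groups (OMOM and OMe), the TIPS group shielding the other two, and the aryllithium adds to boron of 9 to give borate 11, whose aryl group shifts to carbon with loss of chloride on warming (Matteson-type substitution of a halomethylboronic ester), forming C4a–C4 without touching the diol centres.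

Step 5
Reactants: 13 4-bromoresorcinol
Product: 14 2-bromo-5-(triisopropylsilyloxy)phenol
Conditions: TIPSCl (1.0 equiv), imidazole, CH2Cl2–DMF, 0 °C
Reagents that add atoms: triisopropylsilyl chloride, CC(C)[Si](Cl)(C(C)C)C(C)C
Why: Sterically controlled silylation, in which the hydroxyl para to bromine is unhindered whereas the one ortho to bromine is shielded and hydrogen-bonded to the halogen, so that the bulky chloride should react at the former.

Step 6
Reactants: 14 2-bromo-5-(triisopropylsilyloxy)phenol; 15 3-chloro-3-methylbut-1-yne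
Product: 16 [4-bromo-3-(2-methylbut-3-yn-2-yloxy)phenoxy]triisopropylsilane
Conditions: 15, DBU, CuCl2·2H2O (1 mol %), MeCN, 0 °C → rt
Reagents that add atoms: 3-chloro-3-methylbut-1-yne 15, C#CC(C)(C)Cl
Why: Copper-catalysed O-propargylation of a phenol with a tertiary propargylic chloride under amidine base is the standard entry to 1,1-dimethylpropargyl aryl ethers and avoids the carbonate or hydroxide bases that could strip the aryl silyl ether.

Step 7
Reactants: 16 [4-bromo-3-(2-methylbut-3-yn-2-yloxy)phenoxy]triisopropylsilane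
Product: 17 8-bromo-2,2-dimethyl-5-(triisopropylsilyloxy)-2H-chromene
Conditions: N,N-diethylaniline, 190 °C
Reagents that add atoms: none
Why: Aromatic propargyl Claisen rearrangement, enolisation, 1,5-hydrogen shift and oxa-6π-electrocyclisation close ring D in one thermal operation, and because bromine blocks one ortho position the [3,3] shift is productive only at the carbon between the two oxygens, which gives the required 5-oxy-8-bromo pattern.

Step 8
Reactants: 12 ring A benzylboronic ester of the (R,R)-diol; 17 8-bromo-2,2-dimethyl-5-(triisopropylsilyloxy)-2H-chromene; 18 dichloromethane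
Product: 23 (4R,5R)-4,5-dicyclohexyl-2-{(1R)-1-[2,2-dimethyl-5-(triisopropylsilyloxy)-2H-chromen-8-yl]-2-[2-methoxy-6-(methoxymethoxy)-4-(triisopropylsilyloxy)phenyl]ethyl}-1,3,2-dioxaborolane, via Grignard reagent 19 (not isolated), via lithium dichloromethylborate 20 (not isolated), via (S)-α-chloro boronate 21 (not isolated), via bromomagnesium arylborate 22 (not isolated)
Conditions: 18, n-BuLi, THF, −100 °C, then 12; ZnCl2 (0.75 equiv, THF), −100 °C → rt, 16 h; then 19 (2.5 equiv, from 17 and Mg turnings, THF, 40 °C), −78 °C → rt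
Reagents that add atoms: dichloromethane 18, ClCCl
Why: Preformed LiCHCl2 adds to boron of 12 to give borate 20, and on warming ZnCl2 abstracts one of the two diastereotopic chlorides while the ring A benzyl group shifts from boron to carbon (C3–C4), which gives the (S)-chloride 21. Grignard reagent 19 then adds to boron of 21, and in borate 22 the ring B aryl group migrates anti to the remaining C–Cl bond (C3–C1'), so that C3 is inverted and the (1R)-boronate 23 results. The closest known chemistry is this same pair of operations, the Matteson asymmetric homologation of a chiral diol boronic ester followed by Grignard substitution of the α-chloro boronic ester, which is established for benzylboronic esters and for aryl Grignard reagents; no ring is closed in this step. C3 is the only new stereocentre: the C2-symmetric (R,R)-diol makes the two faces of boron equivalent and decides which chloride leaves in the ZnCl2-bound transition state, the second shift is stereospecific, and a minor C3 epimer would be a diastereomer of 23 that can be removed while the auxiliary is still attached. The step needs addition to boron rather than deprotonation of the B–CH2–Ar protons, carbon rather than oxygen migration, and no chloride-induced epimerisation of 21; the low temperature with preformed carbenoid, the good migratory aptitude of benzyl and electron-rich aryl groups, and ZnCl2 as chloride scavenger secure these in turn. The surplus of 19 allows for its partial transmetalation to zinc, and the MOM, methyl and TIPS ethers and the chromene alkene are inert to all reagents used.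

Step 9
Reactants: 23 (1R)-boronic ester from step 8; 5 chloroiodomethane
Product: 25 (4R,5R)-4,5-dicyclohexyl-2-{(2R)-2-[2,2-dimethyl-5-(triisopropylsilyloxy)-2H-chromen-8-yl]-3-[2-methoxy-6-(methoxymethoxy)-4-(triisopropylsilyloxy)phenyl]propyl}-1,3,2-dioxaborolane, via lithium (chloromethyl)borate 24 (not isolated)
Conditions: 5 (2 equiv), n-BuLi (1.8 equiv, added last), THF, −78 °C → rt
Reagents that add atoms: chloroiodomethane 5, ClCI
Why: Matteson one-carbon homologation, in which chloromethyllithium made in situ adds to boron to give borate 24 and the secondary benzylic carbon C3 migrates with retention of configuration and loss of chloride, forming C3–C2.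

Step 10
Reactants: 25 homologated boronic ester
Product: 26 (2R)-2-[2,2-dimethyl-5-(triisopropylsilyloxy)-2H-chromen-8-yl]-3-[2-methoxy-6-(methoxymethoxy)-4-(triisopropylsilyloxy)phenyl]propan-1-ol
Conditions: NaBO3·4H2O, THF–H2O (1:1), rt
Reagents that add atoms: NaBO3·4H2O (anion drawn as the dimer), [Na+].[Na+].O[B-]1(O)OO[B-](O)(O)OO1
Why: Oxidation of the primary C–B bond by a peroxoborate (1,2-shift from boron to oxygen) gives the alcohol under conditions mild enough for the aryl TIPS ethers, the MOM acetal and the chromene alkene, frees the diol for recovery and does not touch C3.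

Step 11
Reactants: 26 primary alcohol
Product: 27 2-{(2R)-2-[2,2-dimethyl-5-(triisopropylsilyloxy)-2H-chromen-8-yl]-3-hydroxypropyl}-3-methoxy-5-(triisopropylsilyloxy)phenol
Conditions: p-TsOH·H2O (0.1 equiv), MeOH–THF, 40 °C
Reagents that add atoms: none
Why: Acid-catalysed transacetalisation of the phenolic MOM ether with methanol, run with little acid and gentle warming so that the aryl TIPS ethers and the acid-sensitive chromene double bond should survive.

Step 12
Reactants: 27 phenol alcohol
Product: 28 (3R)-3-[2,2-dimethyl-5-(triisopropylsilyloxy)-2H-chromen-8-yl]-5-methoxy-7-(triisopropylsilyloxy)chroman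
Conditions: PPh3, DIAD, THF (0.02 M), 0 °C → rt
Reagents that add atoms: none
Why: Intramolecular Mitsunobu etherification, in which the primary alcohol is activated as its oxyphosphonium salt and displaced by the only free phenol in a 6-exo-tet closure of ring C (O1–C2) at a CH2 carbon, so that C3 is not affected.

Step 13
Reactants: 28 bis-TIPS isoflavan
Product: 29 (3R)-3-(5-hydroxy-2,2-dimethyl-2H-chromen-8-yl)-5-methoxychroman-7-ol (target)
Conditions: TBAF (2.2 equiv), AcOH (2.2 equiv), THF, 0 °C
Reagents that add atoms: none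
Why: Fluoride-mediated cleavage of both aryl silyl ethers, buffered with acetic acid so that the electron-rich phenolates are protonated at once, leaves the alkyl aryl ethers, the chromene and C3 untouched.

## Compound list

1 | 5-methoxyresorcinol | COc1cc(O)cc(O)c1 | starting material
2 | 3-methoxy-5-(triisopropylsilyloxy)phenol | COc1cc(O)cc(O[Si](C(C)C)(C(C)C)C(C)C)c1 | intermediate
3 | triisopropyl[3-methoxy-5-(methoxymethoxy)phenoxy]silane | COc1cc(OCOC)cc(O[Si](C(C)C)(C(C)C)C(C)C)c1 | intermediate
4 | triisopropyl borate | CC(C)OB(OC(C)C)OC(C)C | starting material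
5 | chloroiodomethane | ClCI | starting material
6 | (R,R)-1,2-dicyclohexylethane-1,2-diol | O[C@H](C1CCCCC1)[C@H](O)C1CCCCC1 | starting material
7 | lithium (chloromethyl)triisopropoxyborate | [Li+].ClC[B-](OC(C)C)(OC(C)C)OC(C)C | intermediate
8 | diisopropyl (chloromethyl)boronate | ClCB(OC(C)C)OC(C)C | intermediate
9 | (4R,5R)-2-(chloromethyl)-4,5-dicyclohexyl-1,3,2-dioxaborolane | ClCB1O[C@H](C2CCCCC2)[C@@H](C2CCCCC2)O1 | intermediate
10 | 2-methoxy-6-(methoxymethoxy)-4-(triisopropylsilyloxy)phenyllithium | COc1cc(O[Si](C(C)C)(C(C)C)C(C)C)cc(OCOC)c1[Li] | intermediate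
11 | lithium borate from 10 and 9 (boron bears the ring A aryl group, CH2Cl and the (R,R)-diol) | [Li+].COc1cc(O[Si](C(C)C)(C(C)C)C(C)C)cc(OCOC)c1[B-]1(CCl)O[C@H](C2CCCCC2)[C@@H](C2CCCCC2)O1 | intermediate
12 | (4R,5R)-4,5-dicyclohexyl-2-[2-methoxy-6-(methoxymethoxy)-4-(triisopropylsilyloxy)benzyl]-1,3,2-dioxaborolane | COc1cc(O[Si](C(C)C)(C(C)C)C(C)C)cc(OCOC)c1CB1O[C@H](C2CCCCC2)[C@@H](C2CCCCC2)O1 | intermediate
13 | 4-bromoresorcinol | Oc1ccc(Br)c(O)c1 | starting material
14 | 2-bromo-5-(triisopropylsilyloxy)phenol | Oc1cc(O[Si](C(C)C)(C(C)C)C(C)C)ccc1Br | intermediate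
15 | 3-chloro-3-methylbut-1-yne | C#CC(C)(C)Cl | starting material
16 | [4-bromo-3-(2-methylbut-3-yn-2-yloxy)phenoxy]triisopropylsilane | C#CC(C)(C)Oc1cc(O[Si](C(C)C)(C(C)C)C(C)C)ccc1Br | intermediate
17 | 8-bromo-2,2-dimethyl-5-(triisopropylsilyloxy)-2H-chromene | Brc1ccc(O[Si](C(C)C)(C(C)C)C(C)C)c2c1OC(C)(C)C=C2 | intermediate
18 | dichloromethane | ClCCl | starting material
19 | [2,2-dimethyl-5-(triisopropylsilyloxy)-2H-chromen-8-yl]magnesium bromide | Br[Mg]c1ccc(O[Si](C(C)C)(C(C)C)C(C)C)c2c1OC(C)(C)C=C2 | intermediate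
20 | lithium borate from 12 and LiCHCl2 (boron bears the ring A benzyl group, CHCl2 and the (R,R)-diol) | [Li+].COc1cc(O[Si](C(C)C)(C(C)C)C(C)C)cc(OCOC)c1C[B-]1(C(Cl)Cl)O[C@H](C2CCCCC2)[C@@H](C2CCCCC2)O1 | intermediate
21 | (4R,5R)-2-{(1S)-1-chloro-2-[2-methoxy-6-(methoxymethoxy)-4-(triisopropylsilyloxy)phenyl]ethyl}-4,5-dicyclohexyl-1,3,2-dioxaborolane | COc1cc(O[Si](C(C)C)(C(C)C)C(C)C)cc(OCOC)c1C[C@@H](Cl)B1O[C@H](C2CCCCC2)[C@@H](C2CCCCC2)O1 | intermediate
22 | bromomagnesium borate from 21 and 19 (boron bears the (1S)-chloroalkyl group, the ring B aryl group and the (R,R)-diol) | Br[Mg+].COc1cc(O[Si](C(C)C)(C(C)C)C(C)C)cc(OCOC)c1C[C@@H](Cl)[B-]1(c2ccc(O[Si](C(C)C)(C(C)C)C(C)C)c3c2OC(C)(C)C=C3)O[C@H](C2CCCCC2)[C@@H](C2CCCCC2)O1 | intermediate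
23 | (4R,5R)-4,5-dicyclohexyl-2-{(1R)-1-[2,2-dimethyl-5-(triisopropylsilyloxy)-2H-chromen-8-yl]-2-[2-methoxy-6-(methoxymethoxy)-4-(triisopropylsilyloxy)phenyl]ethyl}-1,3,2-dioxaborolane | COc1cc(O[Si](C(C)C)(C(C)C)C(C)C)cc(OCOC)c1C[C@H](c1ccc(O[Si](C(C)C)(C(C)C)C(C)C)c2c1OC(C)(C)C=C2)B1O[C@H](C2CCCCC2)[C@@H](C2CCCCC2)O1 | intermediate
24 | lithium borate from 23 and LiCH2Cl (boron bears the (1R)-diarylethyl group, CH2Cl and the (R,R)-diol) | [Li+].COc1cc(O[Si](C(C)C)(C(C)C)C(C)C)cc(OCOC)c1C[C@H](c1ccc(O[Si](C(C)C)(C(C)C)C(C)C)c2c1OC(C)(C)C=C2)[B-]1(CCl)O[C@H](C2CCCCC2)[C@@H](C2CCCCC2)O1 | intermediate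
25 | (4R,5R)-4,5-dicyclohexyl-2-{(2R)-2-[2,2-dimethyl-5-(triisopropylsilyloxy)-2H-chromen-8-yl]-3-[2-methoxy-6-(methoxymethoxy)-4-(triisopropylsilyloxy)phenyl]propyl}-1,3,2-dioxaborolane | COc1cc(O[Si](C(C)C)(C(C)C)C(C)C)cc(OCOC)c1C[C@H](c1ccc(O[Si](C(C)C)(C(C)C)C(C)C)c2c1OC(C)(C)C=C2)CB1O[C@H](C2CCCCC2)[C@@H](C2CCCCC2)O1 | intermediate
26 | (2R)-2-[2,2-dimethyl-5-(triisopropylsilyloxy)-2H-chromen-8-yl]-3-[2-methoxy-6-(methoxymethoxy)-4-(triisopropylsilyloxy)phenyl]propan-1-ol | COc1cc(O[Si](C(C)C)(C(C)C)C(C)C)cc(OCOC)c1C[C@H](c1ccc(O[Si](C(C)C)(C(C)C)C(C)C)c2c1OC(C)(C)C=C2)CO | intermediate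
27 | 2-{(2R)-2-[2,2-dimethyl-5-(triisopropylsilyloxy)-2H-chromen-8-yl]-3-hydroxypropyl}-3-methoxy-5-(triisopropylsilyloxy)phenol | COc1cc(O[Si](C(C)C)(C(C)C)C(C)C)cc(O)c1C[C@H](c1ccc(O[Si](C(C)C)(C(C)C)C(C)C)c2c1OC(C)(C)C=C2)CO | intermediate
28 | (3R)-3-[2,2-dimethyl-5-(triisopropylsilyloxy)-2H-chromen-8-yl]-5-methoxy-7-(triisopropylsilyloxy)chroman | COc1cc(O[Si](C(C)C)(C(C)C)C(C)C)cc2c1C[C@H](c1ccc(O[Si](C(C)C)(C(C)C)C(C)C)c3c1OC(C)(C)C=C3)CO2 | intermediate
29 | (3R)-3-(5-hydroxy-2,2-dimethyl-2H-chromen-8-yl)-5-methoxychroman-7-ol | COc1cc(O)cc2c1C[C@H](c1ccc(O)c3c1OC(C)(C)C=C3)CO2 | target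

## Step count and risks

Total step count: 13.

Longest linear sequence: 9 steps (1, 2, 4, 8, 9, 10, 11, 12, 13). The ring B branch 5, 6, 7, 8 to 13 is equally long.

### Step 8

- **What may go wrong:** Transmetalation of the Grignard reagent to the ZnCl2 left in the flask, together with slow borate formation at the crowded boron, could leave the chloride unsubstituted. Halide exchange could then erode the configuration at C3. Oxygen migration could also compete with carbon migration.
- **Fallback:** reagent-controlled lithiation–borylation in place of auxiliary control. It sets out from aryllithium 10 and bromide 17 and comes back at alcohol 26.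
- Aryllithium 10 is alkylated with oxirane (BF3·OEt2, THF, −78 °C) to 2-arylethanol F1. This is acylated with N,N-diisopropylcarbamoyl chloride (Et3N, CH2Cl2, reflux) to carbamate F2.
- In parallel, 17 is taken through bromine–lithium exchange (n-BuLi, THF, −78 °C) and 2-isopropoxy-4,4,5,5-tetramethyl-1,3,2-dioxaborolane to ring B pinacol boronate F3.
- s-BuLi/(−)-sparteine (Et2O, −78 °C) removes the pro-S hydrogen next to the carbamate oxygen of F2. The configurationally stable organolithium takes up F3 with retention. On warming, the ring B aryl group migrates with inversion and expels the carbamate, which should give the (1R)-pinacol boronate F4, the pinacol analogue of 23.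
- Insertion of CH2 as in step 9 gives pinacol boronate F5, and oxidation as in step 10 gives 26.

### Step 4

- **What may go wrong:** Addition of the doubly ortho-substituted aryllithium to boron may be slow. Attack at the C–Cl bond or proton abstraction from the chloromethyl group may compete. The electron-rich benzylboronate may protodeboronate during purification.
- **Fallback:** C4 is brought in as a formyl carbon and boron is attached afterwards. It sets out from aryllithium 10 and comes back at benzylboronate 12.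
- 10 is formylated with DMF (THF, −78 °C → 0 °C) to aldehyde F6. This is condensed with p-toluenesulfonyl hydrazide (MeOH, rt) to tosylhydrazone F7.
- The sodium salt of F7 (NaH, toluene) is heated with pinacolborane (90 °C). The aryldiazomethane released inserts into the B–H bond and gives pinacol benzylboronate F8.
- Exchange of the diol goes through the crystalline diethanolamine boronate F9 (diethanolamine, Et2O, rt). F9 is shaken with 6 in Et2O/0.1 M aqueous HCl to give 12.

### Step 11

- **What may go wrong:** Acid-promoted addition of methanol to the electron-rich chromene double bond, or its oligomerisation, and partial loss of the aryl silyl ethers, may happen before the acetal is fully cleaved.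
- **Fallback:** acid-free acetal exchange on a pre-activated alcohol, then base-mediated ring closure. It sets out from alcohol 26 and comes back at isoflavan 28.
- 26 is first mesylated (MsCl, Et3N, CH2Cl2, 0 °C) to mesylate F10.
- The MOM ether is then exchanged under non-acidic conditions with TMSOTf/2,2'-bipyridyl (MeCN, 0 °C → rt), which should pass through aryl trimethylsilyl ether F11. Water then frees phenol mesylate F12.
- K2CO3 (acetone, 50 °C) closes ring C by intramolecular Williamson displacement (6-exo-tet at C2, C3 untouched) and gives 28. Both the Brønsted acid of step 11 and the Mitsunobu reaction of step 12 are bypassed.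

## Further compounds

F1 | step 8 | 2-[2-methoxy-6-(methoxymethoxy)-4-(triisopropylsilyloxy)phenyl]ethanol | COc1cc(O[Si](C(C)C)(C(C)C)C(C)C)cc(OCOC)c1CCO
F2 | step 8 | 2-[2-methoxy-6-(methoxymethoxy)-4-(triisopropylsilyloxy)phenyl]ethyl N,N-diisopropylcarbamate | COc1cc(O[Si](C(C)C)(C(C)C)C(C)C)cc(OCOC)c1CCOC(=O)N(C(C)C)C(C)C
F3 | step 8 | 2-[2,2-dimethyl-5-(triisopropylsilyloxy)-2H-chromen-8-yl]-4,4,5,5-tetramethyl-1,3,2-dioxaborolane | CC1(C)OB(OC1(C)C)c1ccc(O[Si](C(C)C)(C(C)C)C(C)C)c2c1OC(C)(C)C=C2
F4 | step 8 | pinacol (1R)-1-[2,2-dimethyl-5-(triisopropylsilyloxy)-2H-chromen-8-yl]-2-[2-methoxy-6-(methoxymethoxy)-4-(triisopropylsilyloxy)phenyl]ethylboronate | COc1cc(O[Si](C(C)C)(C(C)C)C(C)C)cc(OCOC)c1C[C@H](c1ccc(O[Si](C(C)C)(C(C)C)C(C)C)c2c1OC(C)(C)C=C2)B1OC(C)(C)C(C)(C)O1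
F5 | step 8 | pinacol (2R)-2-[2,2-dimethyl-5-(triisopropylsilyloxy)-2H-chromen-8-yl]-3-[2-methoxy-6-(methoxymethoxy)-4-(triisopropylsilyloxy)phenyl]propylboronate | COc1cc(O[Si](C(C)C)(C(C)C)C(C)C)cc(OCOC)c1C[C@H](c1ccc(O[Si](C(C)C)(C(C)C)C(C)C)c2c1OC(C)(C)C=C2)CB1OC(C)(C)C(C)(C)O1
F6 | step 4 | 2-methoxy-6-(methoxymethoxy)-4-(triisopropylsilyloxy)benzaldehyde | COc1cc(O[Si](C(C)C)(C(C)C)C(C)C)cc(OCOC)c1C=O
F7 | step 4 | (E)-N'-[2-methoxy-6-(methoxymethoxy)-4-(triisopropylsilyloxy)benzylidene]-4-methylbenzenesulfonohydrazide | COc1cc(O[Si](C(C)C)(C(C)C)C(C)C)cc(OCOC)c1/C=N/NS(=O)(=O)c1ccc(C)cc1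
F8 | step 4 | pinacol 2-methoxy-6-(methoxymethoxy)-4-(triisopropylsilyloxy)benzylboronate | COc1cc(O[Si](C(C)C)(C(C)C)C(C)C)cc(OCOC)c1CB1OC(C)(C)C(C)(C)O1
F9 | step 4 | diethanolamine 2-methoxy-6-(methoxymethoxy)-4-(triisopropylsilyloxy)benzylboronate | COc1cc(O[Si](C(C)C)(C(C)C)C(C)C)cc(OCOC)c1CB1OCCNCCO1
F10 | step 11 | (2R)-2-[2,2-dimethyl-5-(triisopropylsilyloxy)-2H-chromen-8-yl]-3-[2-methoxy-6-(methoxymethoxy)-4-(triisopropylsilyloxy)phenyl]propyl methanesulfonate | COc1cc(O[Si](C(C)C)(C(C)C)C(C)C)cc(OCOC)c1C[C@H](c1ccc(O[Si](C(C)C)(C(C)C)C(C)C)c2c1OC(C)(C)C=C2)COS(C)(=O)=O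
F11 | step 11 | (2R)-2-[2,2-dimethyl-5-(triisopropylsilyloxy)-2H-chromen-8-yl]-3-[2-methoxy-4-(triisopropylsilyloxy)-6-(trimethylsilyloxy)phenyl]propyl methanesulfonate | COc1cc(O[Si](C(C)C)(C(C)C)C(C)C)cc(O[Si](C)(C)C)c1C[C@H](c1ccc(O[Si](C(C)C)(C(C)C)C(C)C)c2c1OC(C)(C)C=C2)COS(C)(=O)=O
F12 | step 11 | (2R)-2-[2,2-dimethyl-5-(triisopropylsilyloxy)-2H-chromen-8-yl]-3-[2-hydroxy-6-methoxy-4-(triisopropylsilyloxy)phenyl]propyl methanesulfonate | COc1cc(O[Si](C(C)C)(C(C)C)C(C)C)cc(O)c1C[C@H](c1ccc(O[Si](C(C)C)(C(C)C)C(C)C)c2c1OC(C)(C)C=C2)COS(C)(=O)=O
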